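Assumption: the target has no stereocentres and no hindered axis, so it is achiral. The "single enantiomer" requirement is moot and no step needs stereocontrol.

## Retrosynthetic overview
1. The target comes from one global hydrogenolysis of a precursor carrying a benzyl ester on ring C and a benzyl ether at O-4 of ring A.
2. Ring A is not attached as a hindered benzoic acid. A retro-[4+2]/oxa-bridge opening disconnects it to the ring-B O-but-2-ynoate and a 4-benzyloxy-2-silyloxyfuran derived from tetronic acid. This sets the 2,4,5-trioxygenated, 6-methyl pattern in one step.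
3. Ring B is disconnected by retro-Diels–Alder to the ring-C O-but-2-ynoate and 1,1-dimethoxy-3-silyloxybutadiene. The ring forms with 2'-OMe, free 4'-OH and 6'-Me already differentiated.
4. Ester C–O bonds are only ever made with small, unhindered but-2-ynoic acid. The 2,6-disubstituted benzoate esters are never formed by acylation.
5. Ring order: C is purchased as orsellinic acid, B is made by Diels–Alder aromatisation, and A is made by furan Diels–Alder with ring-opening aromatisation.

## Route

**Step 1**
Reactants: 1 acetyl chloride; 2 1,1-dichloroethene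
Product: 3 4,4-dichlorobut-3-en-2-one
Conditions: AlCl3 (1.05 equiv), CH2Cl2, 0 °C → rt; ice/HCl; then Et3N (1 equiv), Et2O, 0 °C; distil
Reagents that add atoms: acetyl chloride CC(=O)Cl; 1,1-dichloroethene C=C(Cl)Cl
Why: In this aliphatic Friedel–Crafts (Kondakov-type) acylation the acylium ion adds to the CH2 terminus to give CH3COCH2CCl3, which loses HCl to form the conjugated β,β-dichloroenone.

**Step 2**
Reactants: 3 4,4-dichlorobut-3-en-2-one; 4 sodium methoxide
Product: 5 4,4-dimethoxybut-3-en-2-one (acetylketene dimethyl acetal)
Conditions: NaOMe (2.2 equiv), MeOH, 0 °C → reflux, 2 h; distil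
Reagents that add atoms: sodium methoxide C[O-].[Na+]
Why: A double conjugate addition–elimination (SNV) at the β-carbon of this vinylogous acid chloride replaces both chlorides, and any ortho-ester over-adduct loses MeOH again on distillation.

**Step 3**
Reactants: 5 4,4-dimethoxybut-3-en-2-one; 6 chlorotrimethylsilane
Product: 7 1,1-dimethoxy-3-(trimethylsilyloxy)buta-1,3-diene
Conditions: TMSCl (1.3 equiv), Et3N (1.5 equiv), ZnCl2 (3 mol %), PhMe, 40 °C, 16 h; filter, distil
Reagents that add atoms: TMSCl C[Si](C)(C)Cl
Why: This is a Danishefsky-type soft enolisation and O-silylation, and because the CH3 is the only enolisable position a single cross-conjugated silyl dienol ether forms.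

**Step 4**
Reactants: 8 orsellinic acid (2,4-dihydroxy-6-methylbenzoic acid); 9 benzyl bromide
Product: 10 benzyl orsellinate (benzyl 2,4-dihydroxy-6-methylbenzoate)
Conditions: BnBr (1.05 equiv), KHCO3 (1.2 equiv), DMF, rt, 16 h
Reagents that add atoms: benzyl bromide BrCc1ccccc1
Why: Bicarbonate ionises only the CO2H for SN2 carboxylate alkylation, so the phenols stay free, and working at rt avoids decarboxylation.

**Step 5**
Reactants: 10 benzyl orsellinate; 11 but-2-ynoic acid (tetrolic acid)
Product: 12 benzyl 4-(but-2-ynoyloxy)-2-hydroxy-6-methylbenzoate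
Conditions: 11 (1.05 equiv), DCC (1.1 equiv), DMAP (5 mol %), CH2Cl2, 0 °C → rt
Reagents that add atoms: but-2-ynoic acid CC#CC(=O)O
Why: Steglich esterification with an unhindered acid takes place only at the free 4-OH because the 2-OH is deactivated by chelation to the ester carbonyl, which is the usual depside selectivity.

**Step 6 (ring B)**
Reactants: 12 aryl but-2-ynoate; 7 1,1-dimethoxy-3-(trimethylsilyloxy)buta-1,3-diene
Product: 13 benzyl 2-hydroxy-4-[(4-hydroxy-2-methoxy-6-methylbenzoyl)oxy]-6-methylbenzoate
Conditions: BSA (1.5 equiv), PhMe, 60 °C, 1 h; then 7 (3 equiv, two portions), sealed tube, 140 °C, 36 h; then 0.5 M HCl, THF, 0 °C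
Reagents that add atoms: diene 7 C=C(O[Si](C)(C)C)C=C(OC)OC
Why: In this Danishefsky/Brassard-type Diels–Alder aromatisation of a β-alkyl ynoate the nucleophilic CH2 terminus bonds to the methyl-bearing β-carbon and the acetal carbon bonds next to the ester, thermal loss of MeOH aromatises the ring to 2-OMe/4-OTMS/6-Me, mild acid then removes the TMS groups, and BSA both masks the ring-C phenol transiently and scavenges the MeOH so that the diene, benzyl ester and aryl ester survive.

**Step 7**
Reactants: 13 didepside phenol; 11 but-2-ynoic acid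
Product: 14 benzyl 4-{[4-(but-2-ynoyloxy)-2-methoxy-6-methylbenzoyl]oxy}-2-hydroxy-6-methylbenzoate
Conditions: 11 (1.05 equiv), DCC (1.1 equiv), DMAP (5 mol %), CH2Cl2, 0 °C → rt
Reagents that add atoms: but-2-ynoic acid CC#CC(=O)O
Why: A second Steglich esterification acylates the only unchelated phenol (ring-B 4-OH), and the existing B–C ester is di-ortho-substituted and does not undergo DMAP-mediated acyl transfer.

**Step 8**
Reactants: 15 tetronic acid (furan-2,4(3H,5H)-dione); 16 benzyl alcohol
Product: 17 4-(benzyloxy)furan-2(5H)-one (benzyl tetronate)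
Conditions: BnOH (1.1 equiv), PPh3, DIAD (1.2 equiv each), THF, 0 °C → rt
Reagents that add atoms: benzyl alcohol OCc1ccccc1
Why: The Mitsunobu reaction of the acidic vinylogous acid (pKa about 4) alkylates the 4-oxygen regioselectively rather than C-3.

**Step 9**
Reactants: 17 benzyl tetronate; 18 tert-butyldimethylsilyl triflate
Product: 19 {[4-(benzyloxy)furan-2-yl]oxy}(tert-butyl)dimethylsilane
Conditions: TBSOTf (1.1 equiv), Et3N (1.5 equiv), CH2Cl2, 0 °C, 1 h; pentane extraction, use directly under Ar
Reagents that add atoms: TBSOTf CC(C)(C)[Si](C)(C)OS(=O)(=O)C(F)(F)F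
Why: This is the standard soft-enolisation route from a butenolide to a 2-silyloxyfuran, in which O-silylation of the electron-rich lactone carbonyl acidifies C5–H and Et3N removes that proton to aromatise the ring.

**Step 10 (ring A, key step)**
Reactants: 14 didepside but-2-ynoate; 19 4-benzyloxy-2-silyloxyfuran
Product: 20 benzyl 4-{[4-({4-(benzyloxy)-2,5-dihydroxy-6-methylbenzoyl}oxy)-2-methoxy-6-methylbenzoyl]oxy}-2-hydroxy-6-methylbenzoate
Conditions: BSA (1.2 equiv), PhMe, 60 °C, 1 h; then 19 (3 equiv), BHT (cat.), sealed tube, Ar, 130 °C, 24–48 h; then Et3N·3HF, THF, 0 °C → rt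
Reagents that add atoms: silyloxyfuran 19 CC(C)(C)[Si](C)(C)Oc1cc(OCc2ccccc2)co1
Why: Proposed new method: furan 19 is an s-cis-locked tetra-oxygenated (Brassard-like) diene whose doubly activated C5 should bond to the methyl-bearing β-carbon of the aryl-ester-activated ynoate while C2 bonds to the α-carbon, after which the 7-oxanorbornadiene ionises at the C2–O bridge bond (the cation is stabilised by OSi) and loses the C5 proton, so the ring oxygen becomes 5-OH, the lactone oxygen becomes 2-O(Si), and 4-OBn and 6-Me fall into place irreversibly, with buffered fluoride then removing the silyl groups without touching the aryl esters; the closest known reaction type is the Diels–Alder/ring-opening aromatisation of 2-silyloxy- and 2-alkoxyfurans with propiolates or acetylenedicarboxylates to give hydroquinone monoethers.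

**Step 11**
Reactants: 20 dibenzyl-protected tridepside
Product: 21 target
Conditions: H2 (1 atm), 10% Pd/C, degassed EtOAc–THF, rt, 2–4 h; filter under Ar, crystallise
Reagents that add atoms: none
Why: Neutral catalytic hydrogenolysis cleaves the benzyl ester and the benzyl ether together while leaving both depside esters and the OMe intact, and it also re-reduces any quinone formed by adventitious air oxidation of ring A.

## Compound list

| No. | Name | SMILES | Role |
|---|---|---|---|
| 1 | acetyl chloride | CC(=O)Cl | starting material |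
| 2 | 1,1-dichloroethene | C=C(Cl)Cl | starting material |
| 3 | 4,4-dichlorobut-3-en-2-one | CC(=O)C=C(Cl)Cl | intermediate |
| 4 | sodium methoxide | C[O-].[Na+] | starting material |
| 5 | 4,4-dimethoxybut-3-en-2-one | CC(=O)C=C(OC)OC | intermediate |
| 6 | chlorotrimethylsilane | C[Si](C)(C)Cl | starting material |
| 7 | 1,1-dimethoxy-3-(trimethylsilyloxy)buta-1,3-diene | C=C(O[Si](C)(C)C)C=C(OC)OC | intermediate |
| 8 | orsellinic acid | Cc1cc(O)cc(O)c1C(=O)O | starting material |
| 9 | benzyl bromide | BrCc1ccccc1 | starting material |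
| 10 | benzyl orsellinate | Cc1cc(O)cc(O)c1C(=O)OCc1ccccc1 | intermediate |
| 11 | but-2-ynoic acid | CC#CC(=O)O | starting material |
| 12 | benzyl 4-(but-2-ynoyloxy)-2-hydroxy-6-methylbenzoate | CC#CC(=O)Oc1cc(C)c(C(=O)OCc2ccccc2)c(O)c1 | intermediate |
| 13 | benzyl 2-hydroxy-4-[(4-hydroxy-2-methoxy-6-methylbenzoyl)oxy]-6-methylbenzoate | COc1cc(O)cc(C)c1C(=O)Oc1cc(C)c(C(=O)OCc2ccccc2)c(O)c1 | intermediate |
| 14 | benzyl 4-{[4-(but-2-ynoyloxy)-2-methoxy-6-methylbenzoyl]oxy}-2-hydroxy-6-methylbenzoate | CC#CC(=O)Oc1cc(C)c(C(=O)Oc2cc(C)c(C(=O)OCc3ccccc3)c(O)c2)c(OC)c1 | intermediate |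
| 15 | tetronic acid | O=C1CC(=O)CO1 | starting material |
| 16 | benzyl alcohol | OCc1ccccc1 | starting material |
| 17 | 4-(benzyloxy)furan-2(5H)-one | O=C1C=C(OCc2ccccc2)CO1 | intermediate |
| 18 | tert-butyldimethylsilyl triflate | CC(C)(C)[Si](C)(C)OS(=O)(=O)C(F)(F)F | starting material |
| 19 | {[4-(benzyloxy)furan-2-yl]oxy}(tert-butyl)dimethylsilane | CC(C)(C)[Si](C)(C)Oc1cc(OCc2ccccc2)co1 | intermediate |
| 20 | benzyl 4-{[4-({4-(benzyloxy)-2,5-dihydroxy-6-methylbenzoyl}oxy)-2-methoxy-6-methylbenzoyl]oxy}-2-hydroxy-6-methylbenzoate | COc1cc(OC(=O)c2c(O)cc(OCc3ccccc3)c(O)c2C)cc(C)c1C(=O)Oc1cc(C)c(C(=O)OCc2ccccc2)c(O)c1 | intermediate |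
| 21 | target (achiral) | COc1cc(OC(=O)c2c(O)cc(O)c(O)c2C)cc(C)c1C(=O)Oc1cc(C)c(C(=O)O)c(O)c1 | target |

## Step count
Total steps: 11.
Longest linear sequence: 7 steps (1 → 2 → 3 → 6 → 7 → 10 → 11). From orsellinic acid the sequence is 6 steps.

## Three steps most likely to fail
1. **Step 10, furan Diels–Alder and aromatisation on a β-methyl ynoate.** Fallback: build ring A as a plain orsellinate by Diels–Alder/retro-Diels–Alder of 14 with the dimedone-derived 5,5-dimethyl-1,3-bis(trimethylsilyloxy)cyclohexa-1,3-diene, which loses isobutene. Then install the 5-oxygen late by Teuber oxidation (Fremy's salt, phosphate buffer). This acts on the only free resorcinol ring, para to its 2-OH, and gives the hydroxy-p-quinone. The final H2/Pd-C step reduces the quinone and removes the benzyl ester.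
2. **Step 6, sluggish cycloaddition or decomposition of the ketene-acetal diene.** Fallback: form the aryl–C(=O) bond instead of the ring. This would be a Pd-catalysed aryloxycarbonylation (CO, Pd/Xantphos, Et3N) of 2-iodo-1-methoxy-3-methyl-5-(triisopropylsilyloxy)benzene with phenol 10, followed by fluoride removal of the TIPS group to reach 13.
3. **Step 9, silyloxyfuran 19 too labile or formed inefficiently.** Fallback: abandon the furan for an open-chain diene, 4-benzyloxy-1-methoxy-1,3-bis(trimethylsilyloxy)buta-1,3-diene, made from methyl 4-(benzyloxy)acetoacetate. Its Diels–Alder reaction with 14 and loss of MeOH gives the isomeric 5-O-benzyl-2,4-dihydroxy tridepside, which converges on 21 in the same hydrogenolysis.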